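**Plan**
Cuts (briarane numbering): C6–Cl ⇒ C6–OH with inversion; C4 carbinol ⇒ C4 ketone; C3–C4 and C4–C5 together, with C4 leaving as CO; C8–C17 (lactone); C8–C9; C11–O and C11–C20; C1–C14 and C10–C11 (Diels–Alder).
Enabling feature: in the ten-membered ring (C1–C10), C4 is the only sp3 atom between C3 of the E-C2=C3 olefin and C5 of the C5=C16 methylene. It is a divinyl carbinol; one oxidation level up it is a divinyl ketone, which is the product of alkenyl iodide + CO + alkenylstannane.
Forward order: the cyclohexenone ring (C1, C10–C14) comes from a Diels–Alder reaction. C9 is joined to a tartrate-derived C5–C8 unit by Ni/Cr coupling. The γ-lactone (O7, C7, C8, C17, C19) closes by an intramolecular Reformatsky reaction. The ten-membered ring closes last, by carbonylative coupling.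
Stereochemistry: C1/C10 come from one catalytic asymmetric Diels–Alder reaction (E-enal gives trans), and C11 is relayed from C10. C6/C7 are bought as D-tartrate, and C8 and C17 are relayed from C7 in the lactone closure. C9 is set by a chiral Cr ligand and C4 by CBS reduction. C6 is inverted in the SN2 chlorination.

Key step: step 22

Assumption: briarane numbering (C1–C20) is used for all intermediates; in steps 3, 12 and 23 the named catalyst or ligand enantiomer is taken to give the drawn configuration (otherwise its mirror image is used); 23 is a mixture of epimers at the CHBr carbon, which is lost in step 17.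

Step 1
Reactants: 1 but-3-en-2-one
Product: 2 2-(triisopropylsilyloxy)buta-1,3-diene
Conditions: TIPSOTf, Et3N, CH2Cl2, 0 °C
Reagents that add atoms: triisopropylsilyl triflate CC(C)[Si](OS(=O)(=O)C(F)(F)F)(C(C)C)C(C)C
Why: Soft enolisation and O-silylation of the methyl ketone should give the cross-conjugated 2-silyloxydiene; no stereocentre is formed.

Step 2
Reactants: 3 (tert-butyldimethylsilyloxy)acetaldehyde; 4 2-(triphenylphosphoranylidene)propanal
Product: 5 (E)-4-(tert-butyldimethylsilyloxy)-2-methylbut-2-enal
Conditions: toluene, 80 °C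
Reagents that add atoms: none
Why: Wittig olefination with a stabilised ylide should give the E-trisubstituted enal, and this geometry later becomes the trans C2/C9 relationship.

Step 3
Reactants: 2 2-(triisopropylsilyloxy)buta-1,3-diene; 5 (E)-enal
Product: 6 cyclohexene TIPS enol ether (C12=C13) with Me and CHO on C1 and CH2OTBS on C10, CHO and CH2OTBS trans
Conditions: (R)-o-tolyl oxazaborolidine·Tf2NH (20 mol %), CH2Cl2, −78 → −40 °C
Reagents that add atoms: none
Why: In this catalytic enantioselective Diels–Alder reaction the formyl-bound cationic oxazaborolidine shields one enal face, the diene terminus next to C–OSi (C11) bonds to the β-carbon C10 ("para" orientation), and suprafacial addition turns the E geometry into trans C1–CHO/C10–CH2OTBS, so C1 and C10 are set together.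

Step 4
Reactants: 6 Diels–Alder adduct
Product: 7 4-formyl-4-methyl-5-(TBSO-methyl)cyclohex-2-enone (C12 ketone, C13=C14)
Conditions: Pd(OAc)2 (1.1 equiv), MeCN, rt → 40 °C
Reagents that add atoms: none
Why: In the Saegusa–Ito oxidation the regiodefined C12=C13 enol ether is palladated at C13, and β-hydride loss is possible only from C14, which should give the C13=C14 enone without touching C1 or C10.

Step 5
Reactants: 7 enone aldehyde
Product: 8 C2 dimethyl acetal of 7
Conditions: TMSOMe (2.5 equiv), TMSOTf (5 mol %), CH2Cl2, −78 °C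
Reagents that add atoms: methoxytrimethylsilane CO[Si](C)(C)C
Why: In TMSOTf-catalysed aprotic acetalisation the aldehyde reacts faster than the conjugated ketone, and the primary TBS ether survives the non-protic conditions.

Step 6
Reactants: 8 acetal enone
Product: 9 C11-methyl enone (Me trans to the C9 arm)
Conditions: LDA, THF, −78 °C; MeI, −78 → −30 °C
Reagents that add atoms: iodomethane CI
Why: In this kinetic α′-enolate alkylation C11 is the only enolisable position (C1 is quaternary), and the C11 configuration does not matter because it is erased in step 7.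

Step 7
Reactants: 9 C11-methyl enone
Product: 10 C11 tertiary α-ketol (OH α, trans to the C9 arm; Me-20 β)
Conditions: KHMDS, THF, −78 °C; 3-phenyl-2-(phenylsulfonyl)oxaziridine, −78 °C
Reagents that add atoms: 3-phenyl-2-(phenylsulfonyl)oxaziridine O=S(=O)(c1ccccc1)N1OC1c1ccccc1
Why: In the Davis enolate hydroxylation the planar C11=C12 enolate is shielded on its β face by the neighbouring C9 arm and by Me-15, so oxygen should enter from the α face and set C11 by relay from C10 and C1.

Step 8
Reactants: 10 α-ketol silyl ether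
Product: 11 C9 primary alcohol (9,11-diol)
Conditions: HF·pyridine, pyridine, THF, 0 °C
Reagents that add atoms: none
Why: Buffered fluoride desilylation should remove the primary TBS group while the hindered dimethyl acetal remains.

Step 9
Reactants: 11 diol
Product: 12 C9 aldehyde (western fragment, free 11-OH)
Conditions: Dess–Martin periodinane, pyridine, CH2Cl2, 0 °C
Reagents that add atoms: none
Why: In the Dess–Martin oxidation only the primary alcohol can be oxidised, and keeping O11 unacylated avoids E1cB loss of a β-acetoxy group and epimerisation at C10.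

Step 10
Reactants: 13 dimethyl (4S,5S)-2,2-dimethyl-1,3-dioxolane-4,5-dicarboxylate (D-tartrate acetonide)
Product: 15 (4R,5R)-4,5-diethynyl-2,2-dimethyl-1,3-dioxolane, via dialdehyde 14 (not isolated)
Conditions: DIBAL-H (2.1 equiv), CH2Cl2, −78 °C; then MeOH, K2CO3, Ohira–Bestmann reagent, −78 °C → rt
Reagents that add atoms: dimethyl (1-diazo-2-oxopropyl)phosphonate COP(=O)(OC)C(=[N+]=[N-])C(C)=O
Why: Half-reduction followed by Seyferth–Gilbert homologation in one flask avoids isolating the epimerisable dialdehyde, and C6 and C7 are carried over unchanged from the chiral pool.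

Step 11
Reactants: 15 diyne acetonide (used in excess)
Product: 17 iodoalkene–alkyne acetonide, CH2=C(I)–C7/C6(acetonide)–C≡CH (eastern fragment), via alkenylstannane 16 (not isolated)
Conditions: Bu3SnH (0.8 equiv), Mo(CO)3(CNt-Bu)3 (2 mol %), hydroquinone, THF, 55 °C; then I2, CH2Cl2, 0 °C
Reagents that add atoms: tributyltin hydride CCCC[SnH](CCCC)CCCC; iodine II
Why: Mo-catalysed hydrostannation of a propargylic ether places tin on the internal carbon, iododestannylation follows, and because the two alkynes of C2-symmetric 15 are homotopic, mono-reaction gives a single product.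

Step 12
Reactants: 12 C9 aldehyde; 17 iodoalkene
Product: 18 C9 allylic alcohol, C10–C9H(OH)–C8(=CH2)–C7
Conditions: CrCl2 (4 equiv), NiCl2 (2 mol %), (R)-oxazoline–sulfonamide ligand, Et3N, THF, rt
Reagents that add atoms: none
Why: The Nozaki–Hiyama–Kishi coupling adds the alkenylchromium species only to the aldehyde (enone, ketol, acetal and alkyne are inert), and C9 is set by the chiral Cr–sulfonamide complex, which overrides the weak Felkin bias of C10.

Step 13
Reactants: 18 9,11-diol
Product: 19 9,11-diacetate
Conditions: Ac2O, DMAP, Et3N, CH2Cl2, rt → 35 °C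
Reagents that add atoms: acetic anhydride CC(=O)OC(C)=O
Why: DMAP-catalysed acylation should install both final acetates (secondary O9 and tertiary O11) in one operation without touching a stereocentre.

Step 14
Reactants: 19 diacetate
Product: 20 C8 ketone
Conditions: O3 (1 equiv, Sudan III end point), CH2Cl2, −78 °C; Me2S
Reagents that add atoms: ozone [O-][O+]=O
Why: In the ozonolysis the 1,1-disubstituted C8=CH2 bond is the only electron-rich π bond, since the enone and the terminal alkyne react much more slowly, so C8 should be unmasked as the ketone.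

Step 15
Reactants: 20 ketone acetonide
Product: 21 C6,C7-diol ketone
Conditions: CSA (10 mol %), MeOH, rt
Reagents that add atoms: none
Why: Under acid-catalysed transketalisation in methanol, exchange at the C2 dimethyl acetal is degenerate, while the acetonide is lost irreversibly as 2,2-dimethoxypropane.

Step 16
Reactants: 21 diol ketone
Product: 23 6-O-TES 7-O-(2-bromopropanoyl) ketone, via 6-O-TES ether 22 (not isolated)
Conditions: TESCl (1.05 equiv), imidazole, CH2Cl2, −40 °C; then pyridine, 2-bromopropanoyl bromide, −20 °C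
Reagents that add atoms: chlorotriethylsilane CC[Si](Cl)(CC)CC; 2-bromopropanoyl bromide CC(Br)C(=O)Br
Why: In this selective silylation followed by acylation, the propargylic O6–H beside the slim alkyne is more accessible than the hydrogen-bonded O7–H beside the C8 ketone, so O7 is left for the acyl bromide.

Step 17
Reactants: 23 bromo ester ketone
Product: 24 β-hydroxy-γ-lactone (8-OH, 17-Me, both cis to the C6 arm)
Conditions: SmI2 (2.2 equiv, slow addition), THF, −78 °C
Reagents that add atoms: none
Why: In the SmI2-mediated intramolecular Reformatsky reaction the C–Br bond is reduced first and the Sm(III) enolate closes the five-membered ring (5-exo-trig) through a Sm-bridged transition state in which the C9 branch lies anti to the C6 arm (setting C8) and the methyl group sits next to O8 rather than next to C7 and C9 (setting C17, Me cis to OH).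

Step 18
Reactants: 24 hydroxy lactone alkyne
Product: 26 C5 iodoalkene, C6–C5(I)=C16H2, via alkenylstannane 25 (not isolated)
Conditions: Bu3SnH (1.1 equiv), Mo(CO)3(CNt-Bu)3 (5 mol %), hydroquinone, THF, 55 °C; then I2, CH2Cl2, 0 °C
Reagents that add atoms: tributyltin hydride CCCC[SnH](CCCC)CCCC; iodine II
Why: As in step 11, α-selective hydrostannation and iododestannylation apply; the propargylic OTES group directs tin to C5, and alkyne hydrostannation is much faster than enone reduction.

Step 19
Reactants: 26 acetal iodoalkene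
Product: 27 C2 aldehyde with 6,8-bis-TES protection
Conditions: TESOTf (4 equiv), 2,6-lutidine (6 equiv), CH2Cl2, 0 °C; then H2O
Reagents that add atoms: triethylsilyl triflate CC[Si](CC)(CC)OS(=O)(=O)C(F)(F)F; water O
Why: Silyl triflate/lutidine cleaves the acetal through a pyridinium salt that is hydrolysed on work-up; this frees the aldehyde under non-acidic conditions that spare the TES ether, and it caps the tertiary O8–H, as step 22 requires.

Step 20
Reactants: 28 dibromomethane
Product: 29 (dibromomethyl)tributylstannane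
Conditions: LDA, THF, −90 °C; Bu3SnCl
Reagents that add atoms: tributyltin chloride CCCC[Sn](Cl)(CCCC)CCCC
Why: Deprotonation gives the carbenoid LiCHBr2, which is stable at low temperature and is stannylated by Bu3SnCl.

Step 21
Reactants: 27 aldehyde; 29 (dibromomethyl)tributylstannane
Product: 30 seco compound with an E-C2=C3–SnBu3 terminus and a C5 iodoalkene terminus
Conditions: CrCl2 (8 equiv, Ni-free), LiI, THF/DMF, rt
Reagents that add atoms: none
Why: In this Takai-type olefination the gem-dichromium reagent adds to the non-enolisable neopentyl aldehyde, anti elimination should give the E-alkenylstannane, and without nickel the 2-iodoalkene is not activated.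

Step 22
Reactants: 30 seco stannane iodide
Product: 31 macrocyclic cross-conjugated dienone (C4 ketone), ten-membered ring closed
Conditions: Pd2(dba)3 (10 mol %), AsPh3 (40 mol %), CO (1 atm), NMP/THF, 50 °C, syringe-pump addition to 1 mM
Reagents that add atoms: carbon monoxide [C-]#[O+]
Why: This is a carbonylative Stille macrocyclisation: Pd(0) inserts into C5–I, CO (the future C4) inserts to give the α-methylene acyl-palladium species, the E-alkenylstannane transfers C3 with retention, and reductive elimination forms C3–C4, so two ring bonds (C4–C5 and C3–C4) arise in one operation. The closest known reaction type is the carbonylative alkenyl halide/alkenylstannane coupling used to close macrocyclic divinyl ketones. The ten-membered ring closes end to end through an eleven-membered palladacycle, helped by four contiguous sp2 ring atoms and by the two trans-fused rings already present at C1/C10 and C7/C8, which act as turn elements. No stereocentre is formed: E-C2=C3 and C5=C16 are carried over from the termini, and C4 is left prochiral for reagent control in step 23. The step needs CO insertion before coupling, which is secured by the CO atmosphere and by the strain of the nine-membered diene that direct coupling would give, and it needs ring closure over oligomerisation, which is secured by slow addition at high dilution. It also needs the acyl-palladium species to escape capture by O8, which would form a six-membered lactone; this is prevented by the O8 TES ether and the absence of base, and the silyl ether at C6 is too poor a leaving group for π-allyl formation.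

Step 23
Reactants: 31 dienone
Product: 32 (4S)-alcohol
Conditions: (R)-Me-CBS (0.5 equiv), catecholborane (1.5 equiv), toluene, −78 °C
Reagents that add atoms: none
Why: In the CBS reduction the α-branched C5 alkenyl side acts as the large group and the C3 alkenyl side as the small group, so the (R)-catalyst should give 4S by 1,2-reduction, while the C12 ketone is protected by the quaternary C11.

Step 24
Reactants: 32 C4 alcohol
Product: 33 4-O-TBS ether
Conditions: TBSOTf, 2,6-lutidine, CH2Cl2, −78 °C
Reagents that add atoms: tert-butyldimethylsilyl triflate CC(C)(C)[Si](C)(C)OS(=O)(=O)C(F)(F)F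
Why: Silylation of the only free hydroxyl masks the ionisation-prone bis-allylic alcohol before C6 is activated.

Step 25
Reactants: 33 tris-silyl ether
Product: 34 C6 alcohol (4-O-TBS and 8-O-TES retained)
Conditions: PPTS (0.2 equiv), MeOH/CH2Cl2, 0 °C
Reagents that add atoms: none
Why: In this selective acid-catalysed methanolysis the secondary TES ether cleaves faster than the tertiary TES ether and the secondary TBS ether.

Step 26
Reactants: 34 C6 alcohol
Product: 35 (6S)-chloride
Conditions: PPh3, hexachloroacetone, CH2Cl2, −30 → 0 °C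
Reagents that add atoms: hexachloroacetone ClC(Cl)(Cl)C(=O)C(Cl)(Cl)Cl
Why: In this Appel-type chlorination chloride displaces the alkoxyphosphonium ion by SN2 with inversion (tartrate configuration → 6S); ionisation is disfavoured by the electron-withdrawing C7–O bond, and SN2′ attack is disfavoured by the strained endocyclic C5=C6 olefin it would create.

Step 27
Reactants: 35 chloride
Product: 36 target CNP0196166.1
Conditions: HF·pyridine, pyridine, THF, 0 °C → rt
Reagents that add atoms: none
Why: Buffered fluoride desilylation should remove the O4 TBS and O8 TES groups without affecting the allylic chloride, the acetates, the enone or the lactone.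

**Compound list**
1 | but-3-en-2-one | C=CC(C)=O | starting material
2 | 2-(triisopropylsilyloxy)buta-1,3-diene | C=CC(=C)O[Si](C(C)C)(C(C)C)C(C)C | intermediate
3 | (tert-butyldimethylsilyloxy)acetaldehyde | O=CCO[Si](C)(C)C(C)(C)C | starting material
4 | 2-(triphenylphosphoranylidene)propanal | CC(C=O)=P(c1ccccc1)(c1ccccc1)c1ccccc1 | starting material
5 | (E)-4-(tert-butyldimethylsilyloxy)-2-methylbut-2-enal | O=C/C(C)=C/CO[Si](C)(C)C(C)(C)C | intermediate
6 | Diels–Alder adduct, TIPS enol ether, C1 CHO trans to C10 CH2OTBS | O=C[C@@]1(C)CC=C(O[Si](C(C)C)(C(C)C)C(C)C)C[C@@H]1CO[Si](C)(C)C(C)(C)C | intermediate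
7 | enone aldehyde | O=C[C@@]1(C)C=CC(=O)C[C@@H]1CO[Si](C)(C)C(C)(C)C | intermediate
8 | C2 dimethyl acetal | COC(OC)[C@@]1(C)C=CC(=O)C[C@@H]1CO[Si](C)(C)C(C)(C)C | intermediate
9 | C11-methyl enone | COC(OC)[C@@]1(C)C=CC(=O)[C@@H](C)[C@@H]1CO[Si](C)(C)C(C)(C)C | intermediate
10 | C11 α-ketol | COC(OC)[C@@]1(C)C=CC(=O)[C@@](C)(O)[C@@H]1CO[Si](C)(C)C(C)(C)C | intermediate
11 | 9,11-diol | COC(OC)[C@@]1(C)C=CC(=O)[C@@](C)(O)[C@@H]1CO | intermediate
12 | C9 aldehyde (western fragment) | COC(OC)[C@@]1(C)C=CC(=O)[C@@](C)(O)[C@@H]1C=O | intermediate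
13 | dimethyl (4S,5S)-2,2-dimethyl-1,3-dioxolane-4,5-dicarboxylate | COC(=O)[C@H]1OC(C)(C)O[C@@H]1C(=O)OC | starting material
14 | tartraldehyde acetonide | O=C[C@H]1OC(C)(C)O[C@@H]1C=O | intermediate
15 | (4R,5R)-4,5-diethynyl-2,2-dimethyl-1,3-dioxolane | C#C[C@H]1OC(C)(C)O[C@@H]1C#C | intermediate
16 | mono α-tributylstannyl alkene | C=C([Sn](CCCC)(CCCC)CCCC)[C@H]1OC(C)(C)O[C@@H]1C#C | intermediate
17 | iodoalkene–alkyne acetonide (eastern fragment) | C=C(I)[C@H]1OC(C)(C)O[C@@H]1C#C | intermediate
18 | coupled C9 allylic alcohol | COC(OC)[C@@]1(C)C=CC(=O)[C@@](C)(O)[C@@H]1[C@H](O)C(=C)[C@H]2OC(C)(C)O[C@@H]2C#C | intermediate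
19 | 9,11-diacetate | COC(OC)[C@@]1(C)C=CC(=O)[C@@](C)(OC(C)=O)[C@@H]1[C@H](OC(C)=O)C(=C)[C@H]2OC(C)(C)O[C@@H]2C#C | intermediate
20 | C8 ketone | COC(OC)[C@@]1(C)C=CC(=O)[C@@](C)(OC(C)=O)[C@@H]1[C@H](OC(C)=O)C(=O)[C@H]2OC(C)(C)O[C@@H]2C#C | intermediate
21 | C6,C7-diol ketone | COC(OC)[C@@]1(C)C=CC(=O)[C@@](C)(OC(C)=O)[C@@H]1[C@H](OC(C)=O)C(=O)[C@@H](O)[C@H](O)C#C | intermediate
22 | 6-O-TES ether | COC(OC)[C@@]1(C)C=CC(=O)[C@@](C)(OC(C)=O)[C@@H]1[C@H](OC(C)=O)C(=O)[C@@H](O)[C@H](O[Si](CC)(CC)CC)C#C | intermediate
23 | 7-O-(2-bromopropanoyl) ester | COC(OC)[C@@]1(C)C=CC(=O)[C@@](C)(OC(C)=O)[C@@H]1[C@H](OC(C)=O)C(=O)[C@@H](OC(=O)C(C)Br)[C@H](O[Si](CC)(CC)CC)C#C | intermediate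
24 | β-hydroxy-γ-lactone | COC(OC)[C@@]1(C)C=CC(=O)[C@@](C)(OC(C)=O)[C@@H]1[C@H](OC(C)=O)[C@]2(O)[C@@H](C)C(=O)O[C@H]2[C@H](O[Si](CC)(CC)CC)C#C | intermediate
25 | C5 alkenylstannane | COC(OC)[C@@]1(C)C=CC(=O)[C@@](C)(OC(C)=O)[C@@H]1[C@H](OC(C)=O)[C@]2(O)[C@@H](C)C(=O)O[C@H]2[C@H](O[Si](CC)(CC)CC)C(=C)[Sn](CCCC)(CCCC)CCCC | intermediate
26 | C5 iodoalkene | COC(OC)[C@@]1(C)C=CC(=O)[C@@](C)(OC(C)=O)[C@@H]1[C@H](OC(C)=O)[C@]2(O)[C@@H](C)C(=O)O[C@H]2[C@H](O[Si](CC)(CC)CC)C(I)=C | intermediate
27 | C2 aldehyde, 6,8-bis-TES | O=C[C@@]1(C)C=CC(=O)[C@@](C)(OC(C)=O)[C@@H]1[C@H](OC(C)=O)[C@]2(O[Si](CC)(CC)CC)[C@@H](C)C(=O)O[C@H]2[C@H](O[Si](CC)(CC)CC)C(I)=C | intermediate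
28 | dibromomethane | BrCBr | starting material
29 | (dibromomethyl)tributylstannane | CCCC[Sn](CCCC)(CCCC)C(Br)Br | intermediate
30 | seco E-alkenylstannane/iodoalkene | CCCC[Sn](CCCC)(CCCC)/C=C/[C@@]1(C)C=CC(=O)[C@@](C)(OC(C)=O)[C@@H]1[C@H](OC(C)=O)[C@]2(O[Si](CC)(CC)CC)[C@@H](C)C(=O)O[C@H]2[C@H](O[Si](CC)(CC)CC)C(I)=C | intermediate
31 | macrocyclic dienone | C=C1C(=O)/C=C/[C@@]2(C)C=CC(=O)[C@@](C)(OC(C)=O)[C@@H]2[C@H](OC(C)=O)[C@]2(O[Si](CC)(CC)CC)[C@@H](C)C(=O)O[C@H]2[C@@H]1O[Si](CC)(CC)CC | intermediate
32 | (4S)-alcohol | C=C1[C@@H](O)/C=C/[C@@]2(C)C=CC(=O)[C@@](C)(OC(C)=O)[C@@H]2[C@H](OC(C)=O)[C@]2(O[Si](CC)(CC)CC)[C@@H](C)C(=O)O[C@H]2[C@@H]1O[Si](CC)(CC)CC | intermediate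
33 | 4-O-TBS ether | C=C1[C@@H](O[Si](C)(C)C(C)(C)C)/C=C/[C@@]2(C)C=CC(=O)[C@@](C)(OC(C)=O)[C@@H]2[C@H](OC(C)=O)[C@]2(O[Si](CC)(CC)CC)[C@@H](C)C(=O)O[C@H]2[C@@H]1O[Si](CC)(CC)CC | intermediate
34 | C6 alcohol | C=C1[C@@H](O[Si](C)(C)C(C)(C)C)/C=C/[C@@]2(C)C=CC(=O)[C@@](C)(OC(C)=O)[C@@H]2[C@H](OC(C)=O)[C@]2(O[Si](CC)(CC)CC)[C@@H](C)C(=O)O[C@H]2[C@@H]1O | intermediate
35 | (6S)-chloride | C=C1[C@@H](O[Si](C)(C)C(C)(C)C)/C=C/[C@@]2(C)C=CC(=O)[C@@](C)(OC(C)=O)[C@@H]2[C@H](OC(C)=O)[C@]2(O[Si](CC)(CC)CC)[C@@H](C)C(=O)O[C@H]2[C@H]1Cl | intermediate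
36 | CNP0196166.1 | C=C1[C@@H](O)/C=C/[C@@]2(C)C=CC(=O)[C@@](C)(OC(C)=O)[C@@H]2[C@H](OC(C)=O)[C@]2(O)[C@@H](C)C(=O)O[C@H]2[C@H]1Cl | target

**Counts:** 27 steps in total; the longest linear sequence is 23 steps (steps 2–9, 12–19, 21–27).

**Steps most likely to fail**
Step 22: the intramolecular tin-to-palladium transfer may be slow. That would allow oligomerisation, protodestannylation, or decay of the acyl-palladium species before the strained ring closes. Fallback: aldehyde 27 is treated with (triphenylphosphoranylidene)acetaldehyde in a Wittig olefination to give the E-enal iodoalkene F1. A Nozaki–Hiyama–Kishi reaction (CrCl2, cat. NiCl2, DMSO/THF, high dilution) then closes C4–C5 directly and rejoins the route at 32. If the 4-epimer prevails, Dess–Martin oxidation gives 31 and step 23 corrects C4.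

Step 17: SmI2 may cleave the α-acyloxy ketone or reduce the enone in competition with C–Br reduction, and the facial selectivity of the ring closure may be poor. Fallback: acetonide ketone 20 is treated with the zinc Reformatsky reagent of methyl 2-bromopropanoate under chelation control, with Zn bridging the ketone oxygen and O7, to give the β-hydroxy ester F2. CSA in MeOH then removes the acetonide and lactonises onto O7 to give the 6-hydroxy lactone F3. Selective silylation of the secondary alcohol (TESCl, imidazole) rejoins the route at 24.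

Step 3: the trisubstituted enal may react sluggishly, a Mukaiyama-type attack at the formyl group may compete, and enantioselectivity may erode. Fallback: enal 5 is combined with the much more reactive, commercial 1-(dimethylamino)-3-(tert-butyldimethylsilyloxy)buta-1,3-diene under hydrogen-bond catalysis by a TADDOL to give the amino enol ether cycloadduct F4. Acetyl chloride at −78 °C triggers β-elimination of the amine and rejoins the route at 7, which bypasses step 4.

**Further compounds**
F1 | step 22 | E-enal iodoalkene | O=C/C=C/[C@@]1(C)C=CC(=O)[C@@](C)(OC(C)=O)[C@@H]1[C@H](OC(C)=O)[C@]2(O[Si](CC)(CC)CC)[C@@H](C)C(=O)O[C@H]2[C@H](O[Si](CC)(CC)CC)C(I)=C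
F2 | step 17 | β-hydroxy ester acetonide | COC(OC)[C@@]1(C)C=CC(=O)[C@@](C)(OC(C)=O)[C@@H]1[C@H](OC(C)=O)[C@](O)([C@@H](C)C(=O)OC)[C@H]2OC(C)(C)O[C@@H]2C#C
F3 | step 17 | 6-hydroxy lactone | COC(OC)[C@@]1(C)C=CC(=O)[C@@](C)(OC(C)=O)[C@@H]1[C@H](OC(C)=O)[C@]2(O)[C@@H](C)C(=O)O[C@H]2[C@H](O)C#C
F4 | step 3 | amino enol ether cycloadduct | O=C[C@@]1(C)[C@@H](N(C)C)C=C(O[Si](C)(C)C(C)(C)C)C[C@@H]1CO[Si](C)(C)C(C)(C)C
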